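The complex with one exchanged is the product I want, and in the green run it is still climbing at the last reading: 15.4% after 40.0 min, then 18.1% after 60.0 min.

| flask | starting complex | incoming ligand | protic impurity | remark | time |
|---|---|---|---|---|---|
| green | 0.26 M | 0.47 M | 0.078 M | run made earlier |  |
| flask | 0.26 M | 0.312 M | 0.0780 M |  | 10 h |

green run (percent of the starting complex charged)

| time / min | complex with one exchanged / % | complex with three exchanged / % |
|---|---|---|
| 5.00 | 3.0 | 0 |
| 8.00 | 4.9 | 0.5 |
| 12.0 | 6.6 | 0 |
| 15.0 | 7.9 | 0 |
| 25.0 | 11.8 | 0.1 |
| 40.0 | 15.4 | 0.4 |
| 60.0 | 18.1 | 0.4 |

(each reading ± 0.3 percentage points)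

- what was read earlier has a scatter of 0.3 percentage points, one standard deviation
- no earlier run changes the charge of incoming ligand; that part of a forecast is a guess

- time up to 10 h at which complex with one exchanged stands highest
- the amount of complex with one exchanged, in percent of the starting complex charged, at that time

If the exchange is pseudo-first-order in a steady ligand level, time and ligand count as a product. The green run's last reading should then recur here after 1.51 h, since the charge falls from 1.81 to 1.20 equivalents on starting complex.

But the ligand does not stay steady. Exchange takes some, and the protic impurity, 0.300 equivalents in each flask, may take some too, and that costs the smaller charge more. So I replace the falling ligand by its mean, taking half of the impurity and of the green reading off the charge. That gives 1.57 equivalents in green and 0.960 here.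

The ligand dose, mean equivalents times time 1.57 h, is one equivalent held for that long at green's last reading. This flask reaches it after 1.63 h. I expect about 18.1% by then and the peak somewhat later. My doubt is that a loss needing no ligand would run by the clock and not by the dose.

The forecast reads the bend as “a reversible first exchange, or something else stalling it” and says 17% at 3.5 h, later than my time.

The simulation gives 16.9% at 2.27 h.

    protic impurity + incoming ligand → quenched reagent (k = 5.50 × 10⁻⁴ M⁻¹ s⁻¹)
    complex with two exchanged + incoming ligand ⇌ leaving ligand + complex with three exchanged (K = 0.210, k = 3.10 × 10⁻⁴ M⁻¹ s⁻¹)
    complex with one exchanged → decomposed reagent (k = 8.00 × 10⁻⁵ s⁻¹)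
    starting complex + incoming ligand ⇌ leaving ligand + complex with one exchanged (K = 55.0, k = 2.30 × 10⁻⁴ M⁻¹ s⁻¹)
    complex with one exchanged + incoming ligand ⇌ leaving ligand + complex with two exchanged (K = 0.480, k = 4.10 × 10⁻⁴ M⁻¹ s⁻¹)
    starting complex + complex with two exchanged → side product (k = 0.00200 M⁻¹ s⁻¹)

That peak comes later than my 1.63 h and lower than the level I expected, at a dose of 2.18 h. At 1.75 h in this flask the complex with one exchanged is still made 1.18 times faster than it is used up, each step taken net, while its ligand-free loss to decomposed reagent runs at 1.1 times the forward step alone to complex with two exchanged.

In the neighbour flask with 0.53 M of incoming ligand, the mean of 1.80 equivalents reaches the dose after 0.872 h, so I look for the green level by then and a peak above it. The computed peak there is 21.1%.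

The readings stem from a simulated flask for an exercise, and the scatter is random.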